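**Plan**

- Retrosynthetic cuts, in order: the two O–C1(ring D) bonds from the C4 oxygen of each ring C; the two O–C1(ring C) bonds from the C1 and C3 oxygens of ring B; the O–C2(ring B) bond from ring A; the two ring D–ring E biaryl bonds.
- Enabling feature: in the pentasubstituted ring D the ether carbon C1 is para to the hydroxyl carbon C4 (C2 and C6 carry OH, C5 carries ring E). The same para O/O relation recurs in ring C (C1/C4) and ring B (C2/C5), so each of these oxygens can travel as a formyl group that activates a para fluoride for SNAr and is afterwards oxidised to the phenol.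
- One aldehyde, 4-fluoro-3,5-dimethoxybenzaldehyde, serves three times: as ring B (benzyl in place of methyl), as ring C, and, after bromination and Suzuki coupling with ring E, as the ring D–E unit.
- Forward order, from the centre outwards: ring A + ring B → hub diol; + two rings C → tetramer bis-aldehyde → bis-phenol; + two ring D–E units → octamer bis-aldehyde → bis-phenol → global O-demethylation.
- No ring is built (all eight benzene rings are bought). There is no stereocentre, and the ring D–ring E axes are not stereogenic because ring E is symmetric, so no stereocontrol is needed.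

Key step: step 13

Assumption: compounds 1, 6 and 10 are catalogue chemicals.

**Route**

Step 1
Reactants: 1 2-fluoro-1,3-dimethoxybenzene
Product: 3 5-bromo-2-fluoro-1,3-dimethoxybenzene, via aryl pinacol boronate 2 (not isolated)
Conditions: [Ir(OMe)(cod)]2 (cat.), 4,4′-di-tert-butyl-2,2′-bipyridine (cat.), B2pin2, THF, 80 °C; evaporate; CuBr2, MeOH–H2O (1:1), 80 °C
Reagents that add atoms: CuBr2, Br[Cu]Br (bromine of 3); B2pin2, CC1(C)OB(OC1(C)C)B1OC(C)(C)C(C)(C)O1 (boryl group of intermediate 2 only)
Why: Iridium-catalysed C–H borylation is sterically controlled and takes C5, the only C–H without an ortho substituent, and CuBr2 then replaces the boryl group by bromine (one-pot borylation–bromodeboronation), giving the meta-to-methoxy pattern that electrophilic substitution cannot deliver.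

Step 2
Reactants: 3 5-bromo-2-fluoro-1,3-dimethoxybenzene
Product: 4 4-fluoro-3,5-dimethoxybenzaldehyde
Conditions: n-BuLi, THF, −78 °C; DMF, −78 °C to 0 °C; aq. HCl
Reagents that add atoms: N,N-dimethylformamide, CN(C)C=O
Why: Bromine–lithium exchange and trapping of the aryllithium with DMF (Bouveault formylation) should be clean because the lithium sits para, not ortho, to fluorine, so no aryne can form.

Step 3
Reactants: 4 4-fluoro-3,5-dimethoxybenzaldehyde
Product: 5 2-bromo-4-fluoro-3,5-dimethoxybenzaldehyde
Conditions: NBS, MeCN, 0 °C to rt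
Reagents that add atoms: N-bromosuccinimide, O=C1CCC(=O)N1Br
Why: Electrophilic aromatic bromination; the two free positions are equivalent, each ortho to one methoxy group and para to the other, and the first bromine slows a second substitution.

Step 4
Reactants: 5 2-bromo-4-fluoro-3,5-dimethoxybenzaldehyde; 6 2,4,6-trimethoxyphenylboronic acid
Product: 7 4-fluoro-3,5-dimethoxy-2-(2,4,6-trimethoxyphenyl)benzaldehyde (ring D–E fluoro-aldehyde)
Conditions: Pd(OAc)2 (cat.), SPhos (2-dicyclohexylphosphino-2′,6′-dimethoxybiphenyl, cat.), K3PO4, toluene–H2O (10:1), 90 °C, excess 6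
Reagents that add atoms: none
Why: Suzuki–Miyaura coupling with a bulky dialkylbiarylphosphine, the ligand class established for tetra-ortho-substituted biaryls and 2,6-dialkoxyarylboronic acids; the ortho formyl group speeds oxidative addition and the aryl fluoride is inert to zerovalent palladium.

Step 5
Reactants: 4 4-fluoro-3,5-dimethoxybenzaldehyde
Product: 8 4-fluoro-3,5-dihydroxybenzaldehyde
Conditions: BBr3, CH2Cl2, −78 °C to rt; H2O
Reagents that add atoms: none
Why: Lewis-acid cleavage of aryl methyl ethers by BBr3; the aldehyde is returned on aqueous work-up and the C–F bond is untouched.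

Step 6
Reactants: 8 4-fluoro-3,5-dihydroxybenzaldehyde
Product: 9 3,5-bis(benzyloxy)-4-fluorobenzaldehyde
Conditions: BnBr, K2CO3, DMF, rt
Reagents that add atoms: benzyl bromide, BrCc1ccccc1
Why: Williamson etherification; the phenoxide oxygens are benzylated at room temperature, where the fluoride, deactivated by the two ortho oxido groups, is not displaced.

Step 7
Reactants: 9 3,5-bis(benzyloxy)-4-fluorobenzaldehyde; 10 3,5-dimethoxyphenol
Product: 11 3,5-bis(benzyloxy)-4-(3,5-dimethoxyphenoxy)benzaldehyde
Conditions: Cs2CO3, DMSO, 100 °C, Ar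
Reagents that add atoms: none
Why: SNAr para to a formyl group; the phenoxide of 10 displaces fluoride through a formyl-stabilised Meisenheimer anion, which makes the ring A–O–C2(ring B) bond and leaves the formyl group where ring B needs its C5 oxygen.

Step 8
Reactants: 11 3,5-bis(benzyloxy)-4-(3,5-dimethoxyphenoxy)benzaldehyde
Product: 13 3,5-bis(benzyloxy)-4-(3,5-dimethoxyphenoxy)phenol, via aryl formate 12 (not isolated)
Conditions: mCPBA, CH2Cl2, 0 °C to rt; aq. Na2S2O3 wash; K2CO3 (cat.), MeOH, rt
Reagents that add atoms: meta-chloroperoxybenzoic acid, OOC(=O)c1cccc(Cl)c1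
Why: Baeyer–Villiger oxidation of an electron-rich benzaldehyde (Dakin-type); the aryl group, made migration-prone by the para aryloxy oxygen, shifts to oxygen in the Criegee adduct, and the formate is cleaved by methanolysis only after the peracid is removed, so the phenol never meets the oxidant.

Step 9
Reactants: 13 3,5-bis(benzyloxy)-4-(3,5-dimethoxyphenoxy)phenol
Product: 14 1,3-bis(benzyloxy)-2-(3,5-dimethoxyphenoxy)-5-methoxybenzene
Conditions: MeI, K2CO3, acetone, reflux
Reagents that add atoms: iodomethane, CI
Why: Williamson methylation of the single free phenol caps the C5 oxygen of ring B in the same form as all other spectator oxygens.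

Step 10
Reactants: 14 1,3-bis(benzyloxy)-2-(3,5-dimethoxyphenoxy)-5-methoxybenzene
Product: 15 2-(3,5-dimethoxyphenoxy)-5-methoxybenzene-1,3-diol (ring A–B hub diol)
Conditions: H2 (1 atm), Pd/C, EtOAc–MeOH, rt
Reagents that add atoms: none
Why: Catalytic hydrogenolysis cleaves only the two benzyl ethers and so frees exactly the C1 and C3 hydroxyls of ring B that are to be arylated; methyl and diaryl ethers are stable.

Step 11
Reactants: 15 2-(3,5-dimethoxyphenoxy)-5-methoxybenzene-1,3-diol; 4 4-fluoro-3,5-dimethoxybenzaldehyde (slight excess over two equivalents)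
Product: 16 tetramer bis-aldehyde (15 with a 4-formyl-2,6-dimethoxyphenyl group on each ring B hydroxyl oxygen)
Conditions: Cs2CO3, DMSO, 110 °C, Ar
Reagents that add atoms: none
Why: Twofold SNAr of the type used in step 7; each ring B phenoxide displaces the para-formyl-activated fluoride of one molecule of 4, forming both O–C1(ring C) bonds and placing a formyl group where each ring C needs its C4 oxygen.

Step 12
Reactants: 16 tetramer bis-aldehyde
Product: 18 tetramer bis-phenol, via tetramer bis-formate 17 (not isolated)
Conditions: mCPBA, CH2Cl2, 0 °C to rt; aq. Na2S2O3 wash; K2CO3 (cat.), MeOH, rt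
Reagents that add atoms: meta-chloroperoxybenzoic acid, OOC(=O)c1cccc(Cl)c1
Why: Twofold Baeyer–Villiger oxidation and formate methanolysis as in step 8; both formyl groups are para to an aryloxy oxygen, so aryl migration is favoured, and a small excess of peracid at low temperature should spare the electron-rich rings.

Step 13
Reactants: 18 tetramer bis-phenol; 7 4-fluoro-3,5-dimethoxy-2-(2,4,6-trimethoxyphenyl)benzaldehyde (slight excess over two equivalents)
Product: 19 octamer bis-aldehyde (18 with a 4-formyl-2,6-dimethoxy-3-(2,4,6-trimethoxyphenyl)phenyl group on each ring C phenol oxygen)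
Conditions: Cs2CO3, DMSO, 4 Å molecular sieves, 120 °C, Ar
Reagents that add atoms: none
Why: The caesium bis-phenoxide of 18 adds through the C4 oxygen of each ring C to the fluorine-bearing carbon of 7 (C1 of the future ring D), giving a Meisenheimer anion whose charge is delocalised onto the para formyl oxygen, and loss of fluoride restores the arene, once on each arm. The closest known reaction type is the SNAr of 4-fluorobenzaldehydes with phenoxides, the first half of the classical fluorobenzaldehyde/Baeyer–Villiger diaryl ether synthesis, already rehearsed in steps 7 and 11 on the aldehyde without ring E. No ring is closed and no stereocentre is formed; only the two O–C1(ring D) bonds are made. The step needs substitution at C–F only and O- rather than C-arylation: fluoride is the sole leaving group para to the formyl group, the methoxy groups are meta to it and are poor nucleofuges, and a caesium phenoxide in DMSO reacts at oxygen. The nucleophilic oxygen is flanked by two ring hydrogens, so the steric load lies only on the electrophile, whose two ortho methoxy groups are small and can turn aside. An excess of 7 with exclusion of water and air should drive both arms to completion and prevent hydroxide attack or oxidation of the electron-rich phenoxide.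

Step 14
Reactants: 19 octamer bis-aldehyde
Product: 21 octamer bis-phenol, via octamer bis-formate 20 (not isolated)
Conditions: mCPBA, CH2Cl2, 0 °C to rt; aq. Na2S2O3 wash; K2CO3 (cat.), MeOH, rt
Reagents that add atoms: meta-chloroperoxybenzoic acid, OOC(=O)c1cccc(Cl)c1
Why: Twofold Baeyer–Villiger oxidation and formate methanolysis; the formyl-bearing C4 of each ring D is para to the new ether oxygen, so ring D migrates to oxygen, and the neighbouring ring E should only slow peracid addition.

Step 15
Reactants: 21 octamer bis-phenol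
Product: 22 CNP0227063.0 (target)
Conditions: BBr3 (large excess), CH2Cl2, −78 °C to rt; H2O; work-up under Ar
Reagents that add atoms: none
Why: Exhaustive Lewis-acid cleavage of the seventeen aryl methyl ethers by BBr3, which does not cleave diaryl ether or biaryl bonds; no stereochemical element is present that could be lost.

**Compound list**

1 | 2-fluoro-1,3-dimethoxybenzene | COc1cccc(OC)c1F | starting material
2 | 2-(4-fluoro-3,5-dimethoxyphenyl)-4,4,5,5-tetramethyl-1,3,2-dioxaborolane (aryl pinacol boronate, not isolated) | COc1cc(B2OC(C)(C)C(C)(C)O2)cc(OC)c1F | intermediate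
3 | 5-bromo-2-fluoro-1,3-dimethoxybenzene | COc1cc(Br)cc(OC)c1F | intermediate
4 | 4-fluoro-3,5-dimethoxybenzaldehyde | COc1cc(C=O)cc(OC)c1F | intermediate
5 | 2-bromo-4-fluoro-3,5-dimethoxybenzaldehyde | COc1cc(C=O)c(Br)c(OC)c1F | intermediate
6 | 2,4,6-trimethoxyphenylboronic acid | COc1cc(OC)c(B(O)O)c(OC)c1 | starting material
7 | 4-fluoro-3,5-dimethoxy-2-(2,4,6-trimethoxyphenyl)benzaldehyde (ring D–E fluoro-aldehyde) | O=Cc1cc(OC)c(F)c(OC)c1-c1c(OC)cc(OC)cc1OC | intermediate
8 | 4-fluoro-3,5-dihydroxybenzaldehyde | O=Cc1cc(O)c(F)c(O)c1 | intermediate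
9 | 3,5-bis(benzyloxy)-4-fluorobenzaldehyde | O=Cc1cc(OCc2ccccc2)c(F)c(OCc2ccccc2)c1 | intermediate
10 | 3,5-dimethoxyphenol | COc1cc(O)cc(OC)c1 | starting material
11 | 3,5-bis(benzyloxy)-4-(3,5-dimethoxyphenoxy)benzaldehyde | COc1cc(OC)cc(Oc2c(OCc3ccccc3)cc(C=O)cc2OCc2ccccc2)c1 | intermediate
12 | 3,5-bis(benzyloxy)-4-(3,5-dimethoxyphenoxy)phenyl formate (not isolated) | COc1cc(OC)cc(Oc2c(OCc3ccccc3)cc(OC=O)cc2OCc2ccccc2)c1 | intermediate
13 | 3,5-bis(benzyloxy)-4-(3,5-dimethoxyphenoxy)phenol | COc1cc(OC)cc(Oc2c(OCc3ccccc3)cc(O)cc2OCc2ccccc2)c1 | intermediate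
14 | 1,3-bis(benzyloxy)-2-(3,5-dimethoxyphenoxy)-5-methoxybenzene | COc1cc(OC)cc(Oc2c(OCc3ccccc3)cc(OC)cc2OCc2ccccc2)c1 | intermediate
15 | 2-(3,5-dimethoxyphenoxy)-5-methoxybenzene-1,3-diol (ring A–B hub diol) | COc1cc(OC)cc(Oc2c(O)cc(OC)cc2O)c1 | intermediate
16 | tetramer bis-aldehyde: 4,4′-{[2-(3,5-dimethoxyphenoxy)-5-methoxy-1,3-phenylene]bis(oxy)}bis(3,5-dimethoxybenzaldehyde) | COc1cc(OC)cc(Oc2c(Oc3c(OC)cc(C=O)cc3OC)cc(OC)cc2Oc2c(OC)cc(C=O)cc2OC)c1 | intermediate
17 | tetramer bis-formate: diformate ester of 18 (not isolated) | COc1cc(OC)cc(Oc2c(Oc3c(OC)cc(OC=O)cc3OC)cc(OC)cc2Oc2c(OC)cc(OC=O)cc2OC)c1 | intermediate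
18 | tetramer bis-phenol: 4,4′-{[2-(3,5-dimethoxyphenoxy)-5-methoxy-1,3-phenylene]bis(oxy)}bis(3,5-dimethoxyphenol) | COc1cc(OC)cc(Oc2c(Oc3c(OC)cc(O)cc3OC)cc(OC)cc2Oc2c(OC)cc(O)cc2OC)c1 | intermediate
19 | octamer bis-aldehyde: 18 with each phenol oxygen bonded to C1 of a 4-formyl-2,6-dimethoxy-3-(2,4,6-trimethoxyphenyl)phenyl group | COc1cc(OC)cc(Oc2c(Oc3c(OC)cc(Oc4c(OC)cc(C=O)c(-c5c(OC)cc(OC)cc5OC)c4OC)cc3OC)cc(OC)cc2Oc2c(OC)cc(Oc3c(OC)cc(C=O)c(-c4c(OC)cc(OC)cc4OC)c3OC)cc2OC)c1 | intermediate
20 | octamer bis-formate: 19 with each formyl group replaced by formyloxy (not isolated) | COc1cc(OC)cc(Oc2c(Oc3c(OC)cc(Oc4c(OC)cc(OC=O)c(-c5c(OC)cc(OC)cc5OC)c4OC)cc3OC)cc(OC)cc2Oc2c(OC)cc(Oc3c(OC)cc(OC=O)c(-c4c(OC)cc(OC)cc4OC)c3OC)cc2OC)c1 | intermediate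
21 | octamer bis-phenol: 19 with each formyl group replaced by hydroxyl (seventeen methyl ethers, two free ring D C4 hydroxyls) | COc1cc(OC)cc(Oc2c(Oc3c(OC)cc(Oc4c(OC)cc(O)c(-c5c(OC)cc(OC)cc5OC)c4OC)cc3OC)cc(OC)cc2Oc2c(OC)cc(Oc3c(OC)cc(O)c(-c4c(OC)cc(OC)cc4OC)c3OC)cc2OC)c1 | intermediate
22 | CNP0227063.0 (nineteen free hydroxyls) | Oc1cc(O)cc(Oc2c(Oc3c(O)cc(Oc4c(O)cc(O)c(-c5c(O)cc(O)cc5O)c4O)cc3O)cc(O)cc2Oc2c(O)cc(Oc3c(O)cc(O)c(-c4c(O)cc(O)cc4O)c3O)cc2O)c1 | target

**Step count and risks**

Total: 15 steps. Longest linear sequence: 13 steps (1, 2, 5 to 15).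

Steps most likely to fail:

1. Step 13. Addition of the phenoxide to the fluorine-bearing carbon may be too slow: that carbon is shielded by two methoxy groups, one of them pressed toward it by the neighbouring ring E, and activation by a single para formyl group is modest. At the temperature then needed, base-induced degradation of the aldehyde could overtake substitution. The fallback changes the order of bond formation. It sets out from 18 and the bromo aldehyde 5, which lacks the buttressing aryl ring and gains inductive activation from bromine. Twofold SNAr (Cs2CO3, DMSO, 100–120 °C) should displace fluoride, the far better nucleofuge, and give the hexameric dibromo bis-aldehyde F1. Twofold Suzuki–Miyaura coupling of this with 6 (Pd(OAc)2, SPhos, K3PO4, toluene–H2O) installs both rings E and returns to the route at 19.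

2. Step 4. Protodeboronation of the di-ortho-methoxy boronic acid may outrun transmetalation onto the hindered arylpalladium bromide, so that the bromide is left unconsumed. The fallback replaces the boron nucleophile by zinc and sets out from 5. Purchased 1,3,5-trimethoxybenzene is deprotonated with n-BuLi in THF to 2,4,6-trimethoxyphenyllithium F2, which is transmetalated with ZnCl2 to (2,4,6-trimethoxyphenyl)zinc chloride F3. Negishi coupling of this with 5 (Pd2(dba)3, SPhos, THF, 60 °C), which tolerates the aldehyde, comes back to the route at 7.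

3. Step 15. Cleavage may stop short at some of the seventeen methyl ethers, and the free polyphenol may oxidise in air or stay bound to boron during isolation, so that no pure product is obtained directly. The fallback isolates the product as a derivative and sets out from 21. The crude BBr3 product is peracetylated (Ac2O, pyridine, DMAP) to the target nonadecaacetate F4, which can be chromatographed on silica and freed from partly methylated congeners (these can be resubjected to BBr3). Deacetylation under argon (K2CO3 cat., degassed MeOH) then comes back to the route at 22.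

**Further compounds**

F1 | step 13 | hexameric dibromo bis-aldehyde: 18 with each phenol oxygen bonded to C1 of a 3-bromo-4-formyl-2,6-dimethoxyphenyl group | COc1cc(OC)cc(Oc2c(Oc3c(OC)cc(Oc4c(OC)cc(C=O)c(Br)c4OC)cc3OC)cc(OC)cc2Oc2c(OC)cc(Oc3c(OC)cc(C=O)c(Br)c3OC)cc2OC)c1
F2 | step 4 | 2,4,6-trimethoxyphenyllithium | [Li]c1c(OC)cc(OC)cc1OC
F3 | step 4 | (2,4,6-trimethoxyphenyl)zinc chloride | COc1cc(OC)c([Zn]Cl)c(OC)c1
F4 | step 15 | nonadecaacetate of 22 | CC(=O)Oc1cc(OC(C)=O)cc(Oc2c(Oc3c(OC(C)=O)cc(Oc4c(OC(C)=O)cc(OC(C)=O)c(-c5c(OC(C)=O)cc(OC(C)=O)cc5OC(C)=O)c4OC(C)=O)cc3OC(C)=O)cc(OC(C)=O)cc2Oc2c(OC(C)=O)cc(Oc3c(OC(C)=O)cc(OC(C)=O)c(-c4c(OC(C)=O)cc(OC(C)=O)cc4OC(C)=O)c3OC(C)=O)cc2OC(C)=O)c1
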